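**Retrosynthetic overview**
- The last ring is the epoxide, from hydroxyl-directed epoxidation of a Z-cyclononene tertiary allylic alcohol; the nine-membered ring comes from ring-closing metathesis (C8=C9) on a tetraene that already holds the furo[2,3-b]pyran acetal.
- Key step: an open-chain (Z)-epoxy allylic alcohol is oxidised to the enal and collapses in one operation (lactolisation, then 5-exo opening of the allylic 13,14-epoxide) to the pyran and the dihydrofuran together, inverting C13 and releasing C14–OH.
- The open chain (C4a, C11a, Z-C4=C12) comes from an Ireland–Claisen rearrangement with chirality transfer from a C12 carbinol, reduced in the same pot.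
- The Claisen ester is built from 3-methylidenehex-5-enoic acid (diketene + allyl Grignard) and an epoxy alcohol made by Nozaki–Hiyama–Kishi coupling of an (S)-linalool-derived iodoenoate (C7) with an organocatalytically made epoxy aldehyde (C13, C14).
- Ring order: pyran + dihydrofuran (together) → nine-membered carbocycle → epoxide.

Assumption: (S)-(+)-linalool is bought in high enantiomeric purity; locants in names follow xenicane numbering of the target (C1 OCH2, C3 acetal CH, C4=C12 dihydrofuran alkene, C13 dihydrofuran OCH, C14/C15 diol carbons, C4a/C11a ring-fusion CH, C5/C6 CH2, C7 carbinol, C8/C9 epoxide, C10 CH2, C11=C19 exocyclic alkene).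

**Step 1**
Reactants: 1 2-methylbut-3-en-2-ol; 2 (E)-but-2-enal (3 equiv)
Product: 3 (2E)-4-hydroxy-4-methylpent-2-enal
Conditions: Hoveyda–Grubbs second-generation catalyst RuCl2(H2IMes)(=CH-C6H4-2-O-i-Pr) (2 mol %), CH2Cl2, 40 °C
Reagents that add atoms: none
Why: Olefin cross-metathesis of a tertiary allylic alcohol (slow to homodimerise) with an enal partner is E-selective, and no stereocentre is formed.

**Step 2**
Reactants: 3 (2E)-4-hydroxy-4-methylpent-2-enal
Product: 4 (2R,3R)-3-(2-hydroxypropan-2-yl)oxirane-2-carbaldehyde (trans-epoxide)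
Conditions: (R)-2-{bis[3,5-bis(trifluoromethyl)phenyl][(trimethylsilyl)oxy]methyl}pyrrolidine (10 mol %), 35% aq H2O2 (1.3 equiv), CH2Cl2, rt; used crude
Reagents that add atoms: hydrogen peroxide, OO
Why: Jørgensen iminium/enamine epoxidation of an (E)-enal gives the trans-epoxy aldehyde in high ee, the (R)-catalyst setting C13 and C14 by catalyst control in the same spatial sense as the (2R,3S) epoxides obtained from simple enals (3R here only because the carbinol substituent outranks C2).

**Step 3**
Reactants: 5 (S)-(+)-linalool
Product: 6 (4S)-4-hydroxy-4-methylhex-5-enal (mainly as its five-membered lactol)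
Conditions: O3 (1.0 equiv, Sudan Red 7B end-point), CH2Cl2/MeOH, −78 °C; Me2S, −78 °C to rt
Reagents that add atoms: ozone, [O-][O+]=O
Why: Ozonolysis with reductive work-up cleaves the electron-rich trisubstituted alkene much faster than the vinyl group, so only the prenyl end is cut and the chiral-pool C7 stereocentre is carried through unchanged.

**Step 4**
Reactants: 6 (4S)-4-hydroxy-4-methylhex-5-enal; 7 methyl (triphenyl-λ5-phosphanylidene)acetate
Product: 9 methyl (2Z,6S)-6-hydroxy-2-iodo-6-methylocta-2,7-dienoate, via iodo ylide 8 (not isolated)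
Conditions: 7, N-iodosuccinimide, CH2Cl2, −20 °C; then 6, rt to 40 °C
Reagents that add atoms: N-iodosuccinimide, O=C1CCC(=O)N1I
Why: One-pot ylide iodination/Wittig olefination through the open aldehyde form of the lactol places the ester trans to the chain, so iodine and C5 are cis in the (Z)-2-iodoenoate, which fixes the later C4=C4a geometry.

**Step 5**
Reactants: 9 methyl (2Z,6S)-6-hydroxy-2-iodo-6-methylocta-2,7-dienoate; 4 (2R,3R)-3-(2-hydroxypropan-2-yl)oxirane-2-carbaldehyde (1.5 equiv)
Product: 10 methyl (2E,6S)-6-hydroxy-2-{(S)-hydroxy[(2S,3R)-3-(2-hydroxypropan-2-yl)oxiran-2-yl]methyl}-6-methylocta-2,7-dienoate (anti epoxy alcohol; 12S,13S,14R)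
Conditions: CrCl2 (4 equiv), NiCl2 (2 mol %), DMSO, rt; chromatographic removal of the minor C12 epimer
Reagents that add atoms: none
Why: Nozaki–Hiyama–Kishi coupling: the alkenylchromium reagent is formed with retention of alkene geometry and adds only to the aldehyde in the presence of ester, epoxide and free hydroxyls, and polar Felkin–Anh (Cornforth) attack anti to the epoxide C–O bond sets C12 as the anti (12S) carbinol.

**Step 6**
Reactants: 11 diketene (4-methylideneoxetan-2-one); 12 allylmagnesium chloride
Product: 13 3-methylidenehex-5-enoic acid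
Conditions: NiCl2 (5 mol %), THF, −78 to 0 °C; aq HCl
Reagents that add atoms: none
Why: Nickel-catalysed ring opening of diketene by a Grignard reagent with cleavage of the vinylic C–O bond (a cross-coupling-type reaction known for 3-methylidenealkanoic acids) gives the acid in one step, and no stereocentre is formed.

**Step 7**
Reactants: 10 anti epoxy alcohol; 13 3-methylidenehex-5-enoic acid
Product: 14 methyl (2E,6S)-6-hydroxy-2-{(S)-[(2S,3R)-3-(2-hydroxypropan-2-yl)oxiran-2-yl][(3-methylidenehex-5-enoyl)oxy]methyl}-6-methylocta-2,7-dienoate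
Conditions: DCC (1.2 equiv), DMAP (10 mol %), CH2Cl2, 0 °C
Reagents that add atoms: none
Why: Steglich esterification acylates only the secondary C12 hydroxyl (both tertiary alcohols are inert) with retention at C12, and low temperature with catalytic DMAP limits conjugation of the β,γ-unsaturated acid.

**Step 8**
Reactants: 14 C12 ester
Product: 18 open-chain tetraol (4aS,7S,11aR,13S,14R; 4(12)Z), via silyl ketene acetal 15 (not isolated), via trimethylsilyl ester 16 (not isolated), via bis-silyl ether diol 17 (not isolated)
Conditions: LiN(i-Pr)2 (4 equiv), Me3SiCl (6 equiv, internal quench), THF, −78 to 40 °C; evaporate; i-Bu2AlH (8 equiv), CH2Cl2, −78 to −40 °C; aq potassium sodium tartrate; Bu4NF, AcOH, THF, 0 °C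
Reagents that add atoms: none
Why: Ireland–Claisen rearrangement: internal-quench enolisation gives the kinetic silyl ketene acetal with C11 cis to the allylic oxygen, and a chair transition state with the epoxide arm equatorial on C12 and both C11 and C5 axial transfers the C12 configuration to C11a (R) and C4a (S) (the syn outcome known for Z-crotyl-type esters under these conditions) and places C13 cis to C3 on the new C4=C12 alkene, after which i-Bu2AlH reduces the silyl and methyl esters to the two primary alcohols and buffered fluoride removes the transient silyl ethers.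

**Step 9**
Reactants: 18 open-chain tetraol
Product: 21 furo[2,3-b]pyran acetal tetraene (3S,4aS,7S,11aR,13R,14R), via hydroxy enal 19 (not isolated), via lactol 20 (not isolated)
Conditions: MnO2 (15 equiv), CH2Cl2, rt, stopped at full conversion of 18; filter; PPTS (10 mol %), CH2Cl2, 0 °C; Et3N quench
Reagents that add atoms: none
Why: Proposed new method: MnO2 oxidises only the allylic C3–OH to the (Z)-enal, C1–OH closes to the six-membered lactol, and under mild acid the lactol oxygen (or the enal oxygen through an oxocarbenium ion that C1–OH traps) opens the allylic 13,14-epoxide 5-exo with inversion at C13, so the pyran and dihydrofuran form together, C13 becomes R, C14–OH is released with retention and the C3 acetal equilibrates to the isomer with the furan oxygen equatorial on the pyran; the closest known reaction types are acid-catalysed hydroxy-epoxide opening cascades and the cyclisation of (Z)-γ,δ-epoxy enals and enones to furan derivatives.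

**Step 10**
Reactants: 21 furo[2,3-b]pyran acetal tetraene
Product: 22 Z-cyclononene triol (3S,4aS,7S,11aR,13R,14R; 8Z)
Conditions: first-generation Grubbs catalyst RuCl2(PCy3)2(=CHPh) (15 mol %), CH2Cl2 (1 mM), 40 °C
Reagents that add atoms: none
Why: Ring-closing metathesis: the catalyst loads at the unhindered C9 allyl terminus and closes onto the hydroxyl-activated C8 vinyl group held gauche by the trans-diequatorial pyran substituents, the nine-membered ring accepts only the Z alkene, and the first-generation catalyst should not engage the hindered 1,1-disubstituted C11=C19 alkene, which would have to give a trisubstituted cycloheptene next to the C7 quaternary centre.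

**Step 11**
Reactants: 22 Z-cyclononene triol
Product: 23 target (3S,4aS,7S,8R,9R,11aR,13R,14R)
Conditions: VO(acac)2 (5 mol %), t-BuOOH (1.3 equiv), CH2Cl2, 0 °C
Reagents that add atoms: tert-butyl hydroperoxide, CC(C)(C)OO
Why: Hydroxyl-directed epoxidation (Sharpless–Michaelson, VO(acac)2/t-BuOOH): the C7 tertiary allylic alcohol delivers oxygen to its own face of the C8=C9 alkene, giving the cis-epoxy alcohol (8R,9R) as is usual for medium-ring allylic alcohols, faster than the homoallylic C14–OH can direct attack on the dihydrofuran alkene and without touching the exocyclic methylene.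

**Compound list**
1 | 2-methylbut-3-en-2-ol | CC(C)(O)C=C | starting material
2 | (E)-but-2-enal | C/C=C/C=O | starting material
3 | (2E)-4-hydroxy-4-methylpent-2-enal | CC(C)(O)/C=C/C=O | intermediate
4 | (2R,3R)-3-(2-hydroxypropan-2-yl)oxirane-2-carbaldehyde | O=C[C@@H]1O[C@H]1C(C)(C)O | intermediate
5 | (S)-(+)-linalool, (3S)-3,7-dimethylocta-1,6-dien-3-ol | C=C[C@@](C)(O)CCC=C(C)C | starting material
6 | (4S)-4-hydroxy-4-methylhex-5-enal (lactol equilibrium) | C=C[C@@](C)(O)CCC=O | intermediate
7 | methyl (triphenyl-λ5-phosphanylidene)acetate | COC(=O)C=P(c1ccccc1)(c1ccccc1)c1ccccc1 | starting material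
8 | methyl iodo(triphenyl-λ5-phosphanylidene)acetate | COC(=O)C(I)=P(c1ccccc1)(c1ccccc1)c1ccccc1 | intermediate
9 | methyl (2Z,6S)-6-hydroxy-2-iodo-6-methylocta-2,7-dienoate | C=C[C@@](C)(O)CC/C=C(\I)C(=O)OC | intermediate
10 | methyl (2E,6S)-6-hydroxy-2-{(S)-hydroxy[(2S,3R)-3-(2-hydroxypropan-2-yl)oxiran-2-yl]methyl}-6-methylocta-2,7-dienoate | C=C[C@@](C)(O)CC/C=C(/C(=O)OC)[C@H](O)[C@@H]1O[C@H]1C(C)(C)O | intermediate
11 | diketene (4-methylideneoxetan-2-one) | C=C1CC(=O)O1 | starting material
12 | allylmagnesium chloride | C=CC[Mg]Cl | starting material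
13 | 3-methylidenehex-5-enoic acid | C=CCC(=C)CC(=O)O | intermediate
14 | C12 (3-methylidenehex-5-enoyl) ester of 10 (12S,13S,14R; 4(4a)E) | C=C[C@@](C)(O)CC/C=C(/C(=O)OC)[C@H](OC(=O)CC(=C)CC=C)[C@@H]1O[C@H]1C(C)(C)O | intermediate
15 | (E)-trimethylsilyl ketene acetal of 14 (C11 cis to the allylic oxygen), O7 and O15 trimethylsilylated | C=C[C@@](C)(O[Si](C)(C)C)CC/C=C(/C(=O)OC)[C@H](O/C(O[Si](C)(C)C)=C\C(=C)CC=C)[C@@H]1O[C@H]1C(C)(C)O[Si](C)(C)C | intermediate
16 | rearranged C1 trimethylsilyl ester, C3 methyl ester, O7/O15 bis(trimethylsilyl) ether (4aS,7S,11aR,13S,14R; 4(12)Z) | C=CCC(=C)[C@H](C(=O)O[Si](C)(C)C)[C@H](CC[C@](C)(O[Si](C)(C)C)C=C)/C(C(=O)OC)=C/[C@@H]1O[C@H]1C(C)(C)O[Si](C)(C)C | intermediate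
17 | C1,C3-diol, O7/O15 bis(trimethylsilyl) ether (4aS,7S,11aR,13S,14R; 4(12)Z) | C=CCC(=C)[C@H](CO)[C@H](CC[C@](C)(O[Si](C)(C)C)C=C)/C(CO)=C/[C@@H]1O[C@H]1C(C)(C)O[Si](C)(C)C | intermediate
18 | open-chain tetraol: C11a bears CH2OH and penta-1,4-dien-2-yl, C4a bears the (3S)-3-hydroxy-3-methylpent-4-enyl chain, C4 bears CH2OH and the Z alkene to the trans-(13S,14R)-epoxide with the C15 carbinol (4aS,11aR) | C=CCC(=C)[C@H](CO)[C@H](CC[C@](C)(O)C=C)/C(CO)=C/[C@@H]1O[C@H]1C(C)(C)O | intermediate
19 | (Z)-hydroxy enal (C3 aldehyde) of 18 | C=CCC(=C)[C@H](CO)[C@H](CC[C@](C)(O)C=C)/C(C=O)=C/[C@@H]1O[C@H]1C(C)(C)O | intermediate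
20 | pyran lactol (C3 anomers) with Z-alkylidene epoxide arm | C=CCC(=C)[C@@H]1COC(O)/C(=C\[C@@H]2O[C@H]2C(C)(C)O)[C@H]1CC[C@](C)(O)C=C | intermediate
21 | furo[2,3-b]pyran acetal tetraene (3S,4aS,7S,11aR,13R,14R) | C=CCC(=C)[C@@H]1CO[C@H]2O[C@@H]([C@@H](O)C(C)(C)O)C=C2[C@H]1CC[C@](C)(O)C=C | intermediate
22 | tricyclic Z-cyclononene triol (3S,4aS,7S,11aR,13R,14R; 8Z) | C=C1C/C=C\[C@@](C)(O)CC[C@@H]2C3=C[C@H]([C@@H](O)C(C)(C)O)O[C@@H]3OC[C@@H]12 | intermediate
23 | CNP0281409.2 (3S,4aS,7S,8R,9R,11aR,13R,14R) | C=C1C[C@H]2O[C@H]2[C@@](C)(O)CC[C@@H]2C3=C[C@H]([C@@H](O)C(C)(C)O)O[C@@H]3OC[C@@H]12 | target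

**Totals**
Total step count: 11. Longest linear sequence: 8 steps (5 → 6 → 9 → 10 → 14 → 18 → 21 → 22 → 23).

**Steps most likely to fail, with fallbacks**

Step 5 is at risk because the Felkin preference at C12 may be small, the alkenylchromium reagent must keep its geometry, and epoxy aldehyde 4 is fragile. The fallback sets out from 9 and uses the achiral enal 3 in place of 4. The same CrCl2/NiCl2 coupling gives the bis-allylic alcohol F1 as a mixture of C12 epimers. A Sharpless asymmetric epoxidation run as a kinetic resolution (Ti(OiPr)4, L-(+)-diisopropyl tartrate, t-BuOOH, 4 Å sieves, CH2Cl2, −20 °C) then epoxidises the C13=C14 alkene of one epimer only, erythro-selectively. Reagent control thus replaces substrate control for C12, C13 and C14, and the route is rejoined at 10; the acrylate alkene and the tertiary vinyl carbinol are inert to this reagent.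

Step 9 is at risk because lactol 20 can be over-oxidised on MnO2 and because the allylic acetal can lose H13 under acid to give a furan. The fallback sets out from 18 and pushes the MnO2 oxidation on purpose (large excess, long time) to the stable α-alkylidene δ-lactone F2, which can be purified. i-Bu2AlH at −78 °C then gives lactol 20 cleanly, and 20 is closed onto the epoxide with catalytic DBU in CH2Cl2 (alkoxide 5-exo opening, no cation, hence no furan leak), returning to the route at 21.

Step 10 is at risk because the nine-membered closure may be slow on the bicyclic acetal and the 1,1-disubstituted alkene could compete to give a seven-membered ring. The fallback sets out from 18, which is first taken to the lactone F2 as above. Ring-closing metathesis is then run on this trans-disubstituted δ-lactone, a more rigid and acid-insensitive substrate, to give the lactone-fused Z-cyclononene F3. i-Bu2AlH at −78 °C gives the lactol F4, and the dihydrofuran is closed by the same base-mediated epoxide opening, which rejoins the route at 22.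

**Further compounds**
F1 | step 5 | methyl (2E,6S)-2-[(2E)-1,4-dihydroxy-4-methylpent-2-en-1-yl]-6-hydroxy-6-methylocta-2,7-dienoate (both C12 epimers) | C=C[C@@](C)(O)CC/C=C(/C(=O)OC)C(O)/C=C/C(C)(C)O
F2 | step 9 | α-alkylidene δ-lactone (C3 lactone carbonyl; 4aS,7S,11aR,13S,14R; 4(12)Z) | C=CCC(=C)[C@@H]1COC(=O)/C(=C\[C@@H]2O[C@H]2C(C)(C)O)[C@H]1CC[C@](C)(O)C=C
F3 | step 10 | lactone-fused Z-cyclononene (4aS,7S,11aR,13S,14R; 4(12)Z,8Z) | C=C1C/C=C\[C@@](C)(O)CC[C@@H]2/C(=C/[C@@H]3O[C@H]3C(C)(C)O)C(=O)OC[C@@H]12
F4 | step 10 | lactol of F3 (C3 anomers) | C=C1C/C=C\[C@@](C)(O)CC[C@@H]2/C(=C/[C@@H]3O[C@H]3C(C)(C)O)C(O)OC[C@@H]12
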